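**Plan**

1. Last disconnections: the acid and the phenol are unmasked from a methyl ester and a silyl ether, and the C3 CH2OH is traced back to a CH2–O–N alkoxyamine.
2. Strategic cut: the bond between ring-A carbon C3a and C3 of the dihydrofuran ring, opened to an aryl iodide at C3a and a vinyl group on C2, i.e. the (S)-1-arylallyl 2-iodoaryl ether 9.
3. Second cut: the O1–C2 ether bond (iridium-catalysed branched allylic etherification), giving iodophenol 7 and cinnamyl carbonate 5, each made from a benzaldehyde by Wittig chain extension.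
4. Forward: the two arenes are joined through O1–C2; then the only ring made in the synthesis, the dihydrofuran, closes by 5-exo aryl-radical cyclisation with nitroxide capture of the exocyclic carbon.
5. Stereochemistry: C2 (S) comes from the chiral iridium catalyst; C3 (R) is relayed from C2 in the ring closure (2,3-trans); both E alkenes come from stabilised ylides.
6. Enabling feature: O1 sits ortho to C3a on ring A and carries the stereogenic, vinyl-bearing C2, so a radical at C3a is held five atoms from the vinyl carbon that becomes C3.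

Key step: step 7

Remark: benzofuran numbering is used throughout (O1, C2, C3, C3a, C4 to C7, C7a); ring A is the benzo ring.

Assumption: the (Sa,Sc,Sc) phosphoramidite is taken to direct the oxygen nucleophile to the face of the aryl-substituted allyl unit that gives the S ether, as the usual model for cinnamyl electrophiles predicts; if a test run shows the opposite sense, the antipodal ligand is used and nothing else changes.

**Route**

Step 1
Reactants: 1 syringaldehyde (4-hydroxy-3,5-dimethoxybenzaldehyde)
Product: 2 4-[(tert-butyldimethylsilyl)oxy]-3,5-dimethoxybenzaldehyde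
Conditions: TBSCl (1.3 equiv), imidazole (2.5 equiv), DMF, rt
Reagents that add atoms: tert-butyldimethylsilyl chloride, CC(C)(C)[Si](C)(C)Cl
Why: O-silylation of the phenol (silyl ether protection) masks the only acidic OH of the syringyl unit, so that it cannot compete as a nucleophile in step 6, and gives a group that hydroxide removes at the end.

Step 2
Reactants: 2 4-[(tert-butyldimethylsilyl)oxy]-3,5-dimethoxybenzaldehyde
Product: 3 methyl (E)-3-{4-[(tert-butyldimethylsilyl)oxy]-3,5-dimethoxyphenyl}prop-2-enoate
Conditions: Ph3P=CHCO2Me (1.2 equiv), toluene, 90 °C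
Reagents that add atoms: methyl (triphenylphosphoranylidene)acetate, COC(=O)C=P(c1ccccc1)(c1ccccc1)c1ccccc1
Why: Wittig olefination with a stabilised ylide should give the E cinnamate, since the reversible betaine/oxaphosphetane stage of stabilised ylides funnels to the trans alkene.

Step 3
Reactants: 3 methyl (E)-3-{4-[(tert-butyldimethylsilyl)oxy]-3,5-dimethoxyphenyl}prop-2-enoate
Product: 4 (E)-3-{4-[(tert-butyldimethylsilyl)oxy]-3,5-dimethoxyphenyl}prop-2-en-1-ol
Conditions: i-Bu2AlH (2.5 equiv), CH2Cl2, −78 °C; aqueous potassium sodium tartrate (KNaC4H4O6) work-up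
Reagents that add atoms: none
Why: 1,2-reduction of an α,β-unsaturated ester by i-Bu2AlH at low temperature should give the allylic alcohol without touching the alkene or the aryl silyl ether.

Step 4
Reactants: 4 (E)-3-{4-[(tert-butyldimethylsilyl)oxy]-3,5-dimethoxyphenyl}prop-2-en-1-ol
Product: 5 (E)-3-{4-[(tert-butyldimethylsilyl)oxy]-3,5-dimethoxyphenyl}prop-2-en-1-yl methyl carbonate
Conditions: ClCO2Me (1.5 equiv), pyridine (2 equiv), CH2Cl2, 0 °C
Reagents that add atoms: methyl chloroformate, COC(=O)Cl
Why: O-acylation with a chloroformate turns the hydroxyl into the methyl carbonate leaving group that ionises cleanly to an allyl-iridium intermediate and releases only CO2 and methoxide.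

Step 5
Reactants: 6 5-iodovanillin (4-hydroxy-3-iodo-5-methoxybenzaldehyde)
Product: 7 methyl (E)-3-(4-hydroxy-3-iodo-5-methoxyphenyl)prop-2-enoate
Conditions: Ph3P=CHCO2Me (1.2 equiv), toluene, 90 °C
Reagents that add atoms: methyl (triphenylphosphoranylidene)acetate, COC(=O)C=P(c1ccccc1)(c1ccccc1)c1ccccc1
Why: Wittig olefination with the stabilised ylide tolerates the free phenol and should install the E acrylate early, which also makes the phenoxide a better nucleophile and a poorer leaving group than that of the parent aldehyde.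

Step 6
Reactants: 5 (E)-3-{4-[(tert-butyldimethylsilyl)oxy]-3,5-dimethoxyphenyl}prop-2-en-1-yl methyl carbonate; 7 methyl (E)-3-(4-hydroxy-3-iodo-5-methoxyphenyl)prop-2-enoate
Product: 9 methyl (E)-3-{4-[((1S)-1-{4-[(tert-butyldimethylsilyl)oxy]-3,5-dimethoxyphenyl}prop-2-en-1-yl)oxy]-3-iodo-5-methoxyphenyl}prop-2-enoate, via lithium aryloxide 8 (not isolated)
Conditions: 7 (1.5 equiv), LiN(SiMe3)2 (1.45 equiv), THF, 0 °C; then 5, [Ir(cod)Cl]2 (2 mol %), (Sa,Sc,Sc)-O,O'-(1,1'-binaphthalene-2,2'-diyl) N,N-bis(1-phenylethyl)phosphoramidite (4 mol %), THF, rt to 50 °C; water quench; chromatography on Et3N-washed silica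
Reagents that add atoms: LiN(SiMe3)2, [Li+].C[Si](C)(C)[N-][Si](C)(C)C (gives the lithium of 8; no reagent atom other than hydrogen ends in 9)
Why: Iridium-catalysed asymmetric allylic etherification (allylic substitution) should send the aryloxide to the aryl-substituted terminus of the allyl-iridium intermediate, so the branched ether forms with the C2 configuration fixed by the chiral phosphoramidite, while the aryl iodide, the ester and the silyl ether are not engaged by this catalyst.

Step 7
Reactants: 9 methyl (E)-3-{4-[((1S)-1-{4-[(tert-butyldimethylsilyl)oxy]-3,5-dimethoxyphenyl}prop-2-en-1-yl)oxy]-3-iodo-5-methoxyphenyl}prop-2-enoate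
Product: 10 methyl (E)-3-[(2S,3R)-2-{4-[(tert-butyldimethylsilyl)oxy]-3,5-dimethoxyphenyl}-7-methoxy-3-{[(2,2,6,6-tetramethylpiperidin-1-yl)oxy]methyl}-2,3-dihydro-1-benzofuran-5-yl]prop-2-enoate (2,3-trans)
Conditions: TEMPO (5 equiv), Bu3SnH (3 equiv, slow addition), toluene (0.02 M), 60–70 °C, dark; chromatographic removal of any cis isomer
Reagents that add atoms: TEMPO (2,2,6,6-tetramethylpiperidin-1-oxyl), CC1(C)CCCC(C)(C)N1[O]
Why: The tributylstannyl radical (from Bu3SnH and TEMPO) abstracts the iodine of 9, the σ-aryl radical at the future C3a adds to the internal vinyl carbon and so closes the dihydrofuran ring through the C3a–C3 bond, and the primary radical on the exocyclic CH2 is captured by TEMPO, so that the ring, the C3 stereocentre and the oxygen of the future CH2OH arrive in one operation. The closest known reaction type is the aryl radical–alkene cyclisation with nitroxide trapping used to make 3-(hydroxymethyl)indolines and 3-(hydroxymethyl)-2,3-dihydrobenzofurans from N- or O-allyl 2-iodoarenes. The ring closes in the 5-exo-trig mode, which for an ortho-allyloxyaryl radical should be far faster than 6-endo closure, than bimolecular capture of the aryl radical by TEMPO and than hydrogen transfer from Bu3SnH. The new C3 stereocentre is controlled by the C2 stereocentre from step 6: in the early, envelope-like transition state the C2 aryl group is pseudo-equatorial and the vinyl CH2 terminus turns to the opposite face, which should give the 2,3-trans (2S,3R) isomer, and C2 is untouched because no bond to it is made or broken. The step needs chemoselectivity for the aryl iodide over the cinnamate and capture of the primary radical before hydrogen transfer; the ortho placement of iodine and allyloxy group on ring A, the reversibility of stannyl addition to the cinnamate and the excess of TEMPO over slowly added Bu3SnH should secure both, and with both ortho positions of the aryl ether substituted no Claisen rearrangement competes at this temperature.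

Step 8
Reactants: 10 methyl (E)-3-[(2S,3R)-2-{4-[(tert-butyldimethylsilyl)oxy]-3,5-dimethoxyphenyl}-7-methoxy-3-{[(2,2,6,6-tetramethylpiperidin-1-yl)oxy]methyl}-2,3-dihydro-1-benzofuran-5-yl]prop-2-enoate
Product: 11 methyl (E)-3-[(2S,3R)-2-{4-[(tert-butyldimethylsilyl)oxy]-3,5-dimethoxyphenyl}-3-(hydroxymethyl)-7-methoxy-2,3-dihydro-1-benzofuran-5-yl]prop-2-enoate
Conditions: Zn dust (excess), AcOH/THF/H2O (3:1:1), 50 °C
Reagents that add atoms: none
Why: Dissolving-metal reduction of the N–O bond of the alkoxyamine by zinc in acetic acid should free the primary alcohol, with the C–O bond and both stereocentres untouched and the cinnamate and aryl silyl ether inert to this reductant.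

Step 9
Reactants: 11 methyl (E)-3-[(2S,3R)-2-{4-[(tert-butyldimethylsilyl)oxy]-3,5-dimethoxyphenyl}-3-(hydroxymethyl)-7-methoxy-2,3-dihydro-1-benzofuran-5-yl]prop-2-enoate
Product: 13 (E)-3-[(2S,3R)-2-(4-hydroxy-3,5-dimethoxyphenyl)-3-(hydroxymethyl)-7-methoxy-2,3-dihydro-1-benzofuran-5-yl]prop-2-enoic acid (target), via dilithium carboxylate phenoxide 12 (not isolated)
Conditions: LiOH·H2O (6 equiv), THF/MeOH/H2O (3:1:1), rt to 40 °C; then 1 M HCl to pH 3, 0 °C
Reagents that add atoms: lithium hydroxide monohydrate, [Li+].[OH-].O (the hydroxide oxygen becomes the acid OH; lithium sits in 12)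
Why: Saponification of the methyl ester and hydroxide cleavage of the phenolic silyl ether should occur in the same pot, and because C3 carries no acidifying group and the temperature is low, neither β-elimination of the ring-A phenoxide nor quinone-methide opening at C2 is expected.

**Compound list**

1 | syringaldehyde (4-hydroxy-3,5-dimethoxybenzaldehyde) | COc1cc(C=O)cc(OC)c1O | starting material
2 | 4-[(tert-butyldimethylsilyl)oxy]-3,5-dimethoxybenzaldehyde | COc1cc(C=O)cc(OC)c1O[Si](C)(C)C(C)(C)C | intermediate
3 | methyl (E)-3-{4-[(tert-butyldimethylsilyl)oxy]-3,5-dimethoxyphenyl}prop-2-enoate | COC(=O)/C=C/c1cc(OC)c(O[Si](C)(C)C(C)(C)C)c(OC)c1 | intermediate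
4 | (E)-3-{4-[(tert-butyldimethylsilyl)oxy]-3,5-dimethoxyphenyl}prop-2-en-1-ol | OC/C=C/c1cc(OC)c(O[Si](C)(C)C(C)(C)C)c(OC)c1 | intermediate
5 | (E)-3-{4-[(tert-butyldimethylsilyl)oxy]-3,5-dimethoxyphenyl}prop-2-en-1-yl methyl carbonate | COC(=O)OC/C=C/c1cc(OC)c(O[Si](C)(C)C(C)(C)C)c(OC)c1 | intermediate
6 | 5-iodovanillin (4-hydroxy-3-iodo-5-methoxybenzaldehyde) | COc1cc(C=O)cc(I)c1O | starting material
7 | methyl (E)-3-(4-hydroxy-3-iodo-5-methoxyphenyl)prop-2-enoate | COC(=O)/C=C/c1cc(I)c(O)c(OC)c1 | intermediate
8 | lithium aryloxide of 7 (lithium 2-iodo-6-methoxy-4-[(E)-3-methoxy-3-oxoprop-1-enyl]phenoxide) | COC(=O)/C=C/c1cc(I)c([O-])c(OC)c1.[Li+] | intermediate (not isolated)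
9 | methyl (E)-3-{4-[((1S)-1-{4-[(tert-butyldimethylsilyl)oxy]-3,5-dimethoxyphenyl}prop-2-en-1-yl)oxy]-3-iodo-5-methoxyphenyl}prop-2-enoate | C=C[C@H](Oc1c(I)cc(/C=C/C(=O)OC)cc1OC)c1cc(OC)c(O[Si](C)(C)C(C)(C)C)c(OC)c1 | intermediate
10 | methyl (E)-3-[(2S,3R)-2-{4-[(tert-butyldimethylsilyl)oxy]-3,5-dimethoxyphenyl}-7-methoxy-3-{[(2,2,6,6-tetramethylpiperidin-1-yl)oxy]methyl}-2,3-dihydro-1-benzofuran-5-yl]prop-2-enoate | COc1cc([C@H]2Oc3c(OC)cc(/C=C/C(=O)OC)cc3[C@@H]2CON2C(C)(C)CCCC2(C)C)cc(OC)c1O[Si](C)(C)C(C)(C)C | intermediate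
11 | methyl (E)-3-[(2S,3R)-2-{4-[(tert-butyldimethylsilyl)oxy]-3,5-dimethoxyphenyl}-3-(hydroxymethyl)-7-methoxy-2,3-dihydro-1-benzofuran-5-yl]prop-2-enoate | COc1cc([C@H]2Oc3c(OC)cc(/C=C/C(=O)OC)cc3[C@@H]2CO)cc(OC)c1O[Si](C)(C)C(C)(C)C | intermediate
12 | dilithium carboxylate phenoxide of the target | COc1cc([C@H]2Oc3c(OC)cc(/C=C/C(=O)[O-])cc3[C@@H]2CO)cc(OC)c1[O-].[Li+].[Li+] | intermediate (not isolated)
13 | (E)-3-[(2S,3R)-2-(4-hydroxy-3,5-dimethoxyphenyl)-3-(hydroxymethyl)-7-methoxy-2,3-dihydro-1-benzofuran-5-yl]prop-2-enoic acid | COc1cc([C@H]2Oc3c(OC)cc(/C=C/C(=O)O)cc3[C@@H]2CO)cc(OC)c1O | target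

**Count and risks**

Total step count: 9. Longest linear sequence: 8 steps (steps 1, 2, 3, 4, 6, 7, 8, 9).

Steps most likely to fail:

1. Step 7. The 5-exo closure may show only a modest preference for approach of the vinyl terminus anti to the C2 aryl group, so that the C3 epimer forms alongside. The fallback replaces kinetic control at C3 by thermodynamic control. It sets out from 11 obtained together with its C3 epimer (the epimeric alkoxyamines being taken through step 8 unseparated). Dess–Martin periodinane (NaHCO3, CH2Cl2, 0 °C) should oxidise the mixture to the 2,3-cis aldehyde F1 and the 2,3-trans aldehyde F2. A catalytic amount of DBU (CH2Cl2, 0 °C, short contact) should convert F1 into F2 by reversible enolisation at C3 alone, so the C2 configuration from step 6 is kept and β-elimination of the ring-A phenoxide is held back. NaBH4 (MeOH, 0 °C) should then reduce the 2,3-trans aldehyde F2 without touching the cinnamate, and the route is rejoined at 11 as the single trans isomer.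

2. Step 6. Attack of the doubly ortho-substituted, weakly nucleophilic aryloxide on the allyl-iridium intermediate may be slow, with loss of branched selectivity. The product ether, which has a good leaving group on an electron-rich allylic and benzylic carbon, may also re-ionise, with erosion of enantiomeric purity. The fallback separates the stereocentre-forming event from the aryl ether formation and sets out from 5. Iridium-catalysed allylic hydroxylation with KHCO3 ([Ir(cod)Cl]2, the antipodal (Ra,Rc,Rc) phosphoramidite, THF/H2O, rt) should give (R)-1-{4-[(tert-butyldimethylsilyl)oxy]-3,5-dimethoxyphenyl}prop-2-en-1-ol F3. Mitsunobu etherification of F3 with phenol 7 (PPh3, DIAD, toluene, −20 °C) should displace the activated hydroxyl with inversion and return to the route at 9.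

3. Step 8. The warm acidic medium needed for N–O reduction may ionise the electron-rich benzylic C2–O1 bond (ring opening or C2 epimerisation), or the reduction may stall. The fallback brings in the oxygen through boron instead of a nitroxide and sets out from 9. Cross-metathesis of the terminal alkene with vinylboronic acid pinacol ester (second-generation Hoveyda–Grubbs catalyst, CH2Cl2, 40 °C) should give the (E)-alkenyl pinacol boronate F4. Reductive 5-exo aryl-radical cyclisation (Bu3SnH, AIBN, toluene, 80 °C), in which the α-boryl radical is quenched by hydrogen transfer, should give the trans 3-(borylmethyl)dihydrobenzofuran F5. Oxidation of the C–B bond of F5 with NaBO3·4H2O (THF/H2O, rt), which proceeds with retention and under near-neutral conditions, rejoins the route at 11.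

**Further compounds**

F1 | step 7 | methyl (E)-3-[(2S,3R)-2-{4-[(tert-butyldimethylsilyl)oxy]-3,5-dimethoxyphenyl}-3-formyl-7-methoxy-2,3-dihydro-1-benzofuran-5-yl]prop-2-enoate (2,3-cis aldehyde) | COc1cc([C@H]2Oc3c(OC)cc(/C=C/C(=O)OC)cc3[C@H]2C=O)cc(OC)c1O[Si](C)(C)C(C)(C)C
F2 | step 7 | methyl (E)-3-[(2S,3S)-2-{4-[(tert-butyldimethylsilyl)oxy]-3,5-dimethoxyphenyl}-3-formyl-7-methoxy-2,3-dihydro-1-benzofuran-5-yl]prop-2-enoate (2,3-trans aldehyde) | COc1cc([C@H]2Oc3c(OC)cc(/C=C/C(=O)OC)cc3[C@@H]2C=O)cc(OC)c1O[Si](C)(C)C(C)(C)C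
F3 | step 6 | (R)-1-{4-[(tert-butyldimethylsilyl)oxy]-3,5-dimethoxyphenyl}prop-2-en-1-ol | C=C[C@@H](O)c1cc(OC)c(O[Si](C)(C)C(C)(C)C)c(OC)c1
F4 | step 8 | methyl (E)-3-{4-[((1S,2E)-1-{4-[(tert-butyldimethylsilyl)oxy]-3,5-dimethoxyphenyl}-3-(4,4,5,5-tetramethyl-1,3,2-dioxaborolan-2-yl)prop-2-en-1-yl)oxy]-3-iodo-5-methoxyphenyl}prop-2-enoate | CC1(C)OB(/C=C/[C@H](Oc2c(I)cc(/C=C/C(=O)OC)cc2OC)c2cc(OC)c(O[Si](C)(C)C(C)(C)C)c(OC)c2)OC1(C)C
F5 | step 8 | methyl (E)-3-[(2S,3S)-2-{4-[(tert-butyldimethylsilyl)oxy]-3,5-dimethoxyphenyl}-7-methoxy-3-[(4,4,5,5-tetramethyl-1,3,2-dioxaborolan-2-yl)methyl]-2,3-dihydro-1-benzofuran-5-yl]prop-2-enoate (2,3-trans) | COc1cc([C@H]2Oc3c(OC)cc(/C=C/C(=O)OC)cc3[C@@H]2CB2OC(C)(C)C(C)(C)O2)cc(OC)c1O[Si](C)(C)C(C)(C)C
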